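**Strategy.** The 7‑hydroxychroman ring of the vestitol‑type half is disconnected across O1–C2 and C3–C4. Its O1–C8a–C4a–C4 array is a latent ortho‑quinone methide of resorcinol, and C2–C3 are the carbonyl and α‑carbons of an arylacetaldehyde. One aminocatalytic formal [4+2] between the enamine of that aldehyde and the quinone methide closes the pyran ring and sets C3 (R) under catalyst control. C2 emerges as a lactol and is then reduced. The aldehyde already carries the trans‑(3R,4S)‑3,4‑diarylchroman half, built by asymmetric transfer hydrogenation of an isoflavanone and an anti‑selective Friedel–Crafts arylation at C4.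

Key step: step 12

Remark (assumptions): 2,6‑dimethoxyphenol, 7‑hydroxychroman‑4‑one, paeonol and 4‑(benzyloxy)‑2‑hydroxybenzaldehyde are taken as commercial. Chroman numbering is O1, C2, C3, C4, C4a–C8a. The lactol is carried as a mixture of C2 anomers, because C2 becomes CH2 in the next step.

**Step 1**
Reactants: 1 2,6‑dimethoxyphenol
Product: 2 2‑(benzyloxy)‑1,3‑dimethoxybenzene
Conditions: BnBr, K2CO3, DMF, 50 °C
Reagents that add atoms: benzyl bromide, BrCc1ccccc1
Why: Williamson etherification of the phenoxide; capping the OH removes its para‑directing effect before the bromination.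

**Step 2**
Reactants: 2 2‑(benzyloxy)‑1,3‑dimethoxybenzene
Product: 3 3‑(benzyloxy)‑1‑bromo‑2,4‑dimethoxybenzene
Conditions: NBS, MeCN, 0 °C → rt
Reagents that add atoms: N‑bromosuccinimide, O=C1CCC(=O)N1Br
Why: Electrophilic aromatic bromination of a 1,2,3‑trialkoxybenzene should go para to one methoxy and ortho to the other, because the flanked central benzyloxy group is twisted out of conjugation.

**Step 3**
Reactants: 4 7‑hydroxychroman‑4‑one
Product: 5 7‑(benzyloxy)chroman‑4‑one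
Conditions: BnBr, K2CO3, acetone, reflux
Reagents that add atoms: benzyl bromide, BrCc1ccccc1
Why: Williamson etherification of the only acidic OH; the benzyl ether later stabilises the C4 cation and is removed in the last step.

**Step 4**
Reactants: 5 7‑(benzyloxy)chroman‑4‑one; 3 3‑(benzyloxy)‑1‑bromo‑2,4‑dimethoxybenzene
Product: 6 rac‑7‑(benzyloxy)‑3‑[3‑(benzyloxy)‑2,4‑dimethoxyphenyl]chroman‑4‑one
Conditions: Pd2(dba)3 (cat.), XPhos, NaOtBu, THF, 70 °C
Reagents that add atoms: none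
Why: Palladium‑catalysed α‑arylation of the ketone enolate with the aryl bromide should stop at mono‑arylation because the α‑aryl ketone is hindered; C3 is formed racemic and labile, which step 5 uses.

**Step 5**
Reactants: 6 rac‑7‑(benzyloxy)‑3‑[3‑(benzyloxy)‑2,4‑dimethoxyphenyl]chroman‑4‑one
Product: 7 (3R,4R)‑7‑(benzyloxy)‑3‑[3‑(benzyloxy)‑2,4‑dimethoxyphenyl]chroman‑4‑ol (3,4‑cis)
Conditions: RuCl[(R,R)‑TsDPEN](p‑cymene) (cat.), HCO2H/Et3N 5:2, EtOAc, 40 °C
Reagents that add atoms: none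
Why: Asymmetric transfer hydrogenation with dynamic kinetic resolution: C3 equilibrates through the enol, the (R,R)‑catalyst reduces the 3R ketone faster and delivers hydride anti to the aryl group, which should set 4R and 3R together as the cis alcohol.

**Step 6**
Reactants: 8 paeonol (1‑(2‑hydroxy‑4‑methoxyphenyl)ethan‑1‑one)
Product: 9 1‑[2‑(benzyloxy)‑4‑methoxyphenyl]ethan‑1‑one
Conditions: BnBr, K2CO3, DMF, 60 °C
Reagents that add atoms: benzyl bromide, BrCc1ccccc1
Why: Williamson etherification; the polar solvent breaks the hydrogen bond of the chelated phenol.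

**Step 7**
Reactants: 9 1‑[2‑(benzyloxy)‑4‑methoxyphenyl]ethan‑1‑one
Product: 10 methyl 2‑[2‑(benzyloxy)‑4‑methoxyphenyl]acetate
Conditions: PhI(OAc)2, H2SO4 (cat.), MeOH/HC(OMe)3, rt
Reagents that add atoms: methanol, CO
Why: Iodine(III)‑mediated oxidative 1,2‑aryl migration of the methyl enol ether formed in situ; the electron‑rich aryl group migrates readily and the orthoester collapses to the methyl arylacetate.

**Step 8**
Reactants: 7 (3R,4R)‑isoflavan‑4‑ol; 10 methyl 2‑[2‑(benzyloxy)‑4‑methoxyphenyl]acetate (excess)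
Product: 11 methyl 2‑{2‑(benzyloxy)‑5‑[(3R,4S)‑7‑(benzyloxy)‑3‑(3‑(benzyloxy)‑2,4‑dimethoxyphenyl)chroman‑4‑yl]‑4‑methoxyphenyl}acetate (3,4‑trans)
Conditions: TsOH·H2O (cat.), HFIP/CH2Cl2, 0 °C → rt
Reagents that add atoms: none
Why: Friedel–Crafts alkylation: the C4 alcohol, para to the 7‑benzyloxy group, ionises to a stabilised benzylic cation, 10 attacks through its C5 (para to OBn, ortho to OMe) anti to the C3 aryl group, so 4S should be set by substrate control while C3 is untouched.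

**Step 9**
Reactants: 11 trans‑diarylchroman methyl ester
Product: 12 2‑{2‑(benzyloxy)‑5‑[(3R,4S)‑7‑(benzyloxy)‑3‑(3‑(benzyloxy)‑2,4‑dimethoxyphenyl)chroman‑4‑yl]‑4‑methoxyphenyl}acetaldehyde
Conditions: DIBAL‑H (1.05 equiv), CH2Cl2, −78 °C; MeOH, Rochelle salt
Reagents that add atoms: none
Why: Partial ester reduction: the aluminium hemiacetal is stable at −78 °C and releases the arylacetaldehyde only on work‑up; the aldehyde is used directly.

**Step 10**
Reactants: 13 4‑(benzyloxy)‑2‑hydroxybenzaldehyde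
Product: 14 5‑(benzyloxy)‑2‑(hydroxymethyl)phenol
Conditions: NaBH4, MeOH, 0 °C
Reagents that add atoms: none
Why: Borohydride reduction of the aldehyde; the acid‑sensitive benzylic alcohol is taken on without delay.

**Step 11**
Reactants: 14 5‑(benzyloxy)‑2‑(hydroxymethyl)phenol
Product: 15 5‑(benzyloxy)‑2‑[(4‑methylbenzenesulfonyl)methyl]phenol
Conditions: TolSO2Na, HCO2H/H2O, rt
Reagents that add atoms: sodium p‑toluenesulfinate, [Na+].[O-]S(=O)c1ccc(C)cc1
Why: Acid‑promoted SN1 substitution: the benzylic cation, stabilised by the ortho‑OH and para‑OBn groups, is captured at sulfur by the sulfinate to give a bench‑stable quinone methide precursor.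

**Step 12**
Reactants: 12 arylacetaldehyde; 15 5‑(benzyloxy)‑2‑[(4‑methylbenzenesulfonyl)methyl]phenol
Product: 18 (3R)‑7‑(benzyloxy)‑3‑{2‑(benzyloxy)‑5‑[(3R,4S)‑7‑(benzyloxy)‑3‑(3‑(benzyloxy)‑2,4‑dimethoxyphenyl)chroman‑4‑yl]‑4‑methoxyphenyl}chroman‑2‑ol (C2 anomers), via o‑quinone methide 16 (not isolated), via E‑enamine 17 (not isolated)
Conditions: (R)‑α,α‑diphenylprolinol trimethylsilyl ether (20 mol%), NaHCO3, CH2Cl2, 0 °C → rt
Reagents that add atoms: none
Why: Bicarbonate induces 1,4‑elimination of sulfinate from 15 to release quinone methide 16 slowly, while the catalyst condenses with 12 to the E‑enamine 17; the enamine α‑carbon adds to the methide carbon (C3–C4), the phenoxide closes onto the iminium carbon by 6‑exo‑trig attack (O1–C2), and the N,O‑acetal is hydrolysed by the water released on enamine formation to give lactol 18 and free catalyst. The closest known reaction type is the aminocatalytic formal [4+2] (Michael addition/hemiacetalisation) of aldehydes with o‑quinone methides generated from 2‑(sulfonylmethyl)phenols. C3 is set by the catalyst: the diphenyl(silyloxy)methyl group shields one face of the anti E‑enamine, the methide adds to the other face, and with the (R)‑catalyst this should give 3R, since the existing stereocentres are too remote to interfere. C2 forms as an anomeric mixture that step 13 erases. The step needs C‑ over N‑alkylation and cross‑ over self‑reaction, which the slow heterogeneous release of 16 and the high nucleophilicity of the conjugated enamine should secure; the closed lactol form protects the α‑aryl stereocentre from enolisation.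

**Step 13**
Reactants: 18 lactol
Product: 19 (3R)‑7‑(benzyloxy)‑3‑{2‑(benzyloxy)‑5‑[(3R,4S)‑7‑(benzyloxy)‑3‑(3‑(benzyloxy)‑2,4‑dimethoxyphenyl)chroman‑4‑yl]‑4‑methoxyphenyl}chroman
Conditions: Et3SiH, BF3·OEt2, CH2Cl2, −78 → −30 °C
Reagents that add atoms: none
Why: Ionic hydrogenation of the lactol: BF3 ionises C2–OH to the cyclic oxocarbenium ion, which silane hydride reduces with the ring O1–C2 bond intact; the low temperature should suppress loss of the C3 proton, so C3 stays R.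

**Step 14**
Reactants: 19 tetra‑O‑benzyl ether
Product: 20 (3R)‑3‑{2‑hydroxy‑5‑[(3R,4S)‑7‑hydroxy‑3‑(3‑hydroxy‑2,4‑dimethoxyphenyl)chroman‑4‑yl]‑4‑methoxyphenyl}chroman‑7‑ol (CNP0202416.1)
Conditions: H2 (1 atm), 10% Pd/C, EtOAc/MeOH, rt
Reagents that add atoms: none
Why: Catalytic hydrogenolysis removes the four benzyl ethers at once; the chroman C–O bonds, the methyl ethers and the diarylmethine C–C bonds are inert, so no stereocentre is touched.

**Compound list**
1 | 2,6‑dimethoxyphenol | COc1cccc(OC)c1O | starting material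
2 | 2‑(benzyloxy)‑1,3‑dimethoxybenzene | COc1cccc(OC)c1OCc1ccccc1 | intermediate
3 | 3‑(benzyloxy)‑1‑bromo‑2,4‑dimethoxybenzene | COc1ccc(Br)c(OC)c1OCc1ccccc1 | intermediate
4 | 7‑hydroxychroman‑4‑one | O=C1CCOc2cc(O)ccc12 | starting material
5 | 7‑(benzyloxy)chroman‑4‑one | O=C1CCOc2cc(OCc3ccccc3)ccc12 | intermediate
6 | rac‑7‑(benzyloxy)‑3‑[3‑(benzyloxy)‑2,4‑dimethoxyphenyl]chroman‑4‑one | O=C1c2ccc(OCc3ccccc3)cc2OCC1c1ccc(OC)c(OCc2ccccc2)c1OC | intermediate
7 | (3R,4R)‑7‑(benzyloxy)‑3‑[3‑(benzyloxy)‑2,4‑dimethoxyphenyl]chroman‑4‑ol | O[C@H]1c2ccc(OCc3ccccc3)cc2OC[C@H]1c1ccc(OC)c(OCc2ccccc2)c1OC | intermediate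
8 | paeonol, 1‑(2‑hydroxy‑4‑methoxyphenyl)ethan‑1‑one | CC(=O)c1ccc(OC)cc1O | starting material
9 | 1‑[2‑(benzyloxy)‑4‑methoxyphenyl]ethan‑1‑one | CC(=O)c1ccc(OC)cc1OCc1ccccc1 | intermediate
10 | methyl 2‑[2‑(benzyloxy)‑4‑methoxyphenyl]acetate | COC(=O)Cc1ccc(OC)cc1OCc1ccccc1 | intermediate
11 | methyl 2‑{2‑(benzyloxy)‑5‑[(3R,4S)‑7‑(benzyloxy)‑3‑(3‑(benzyloxy)‑2,4‑dimethoxyphenyl)chroman‑4‑yl]‑4‑methoxyphenyl}acetate | COc1cc(OCc2ccccc2)c(CC(=O)OC)cc1[C@@H]1c2ccc(OCc3ccccc3)cc2OC[C@H]1c1ccc(OC)c(OCc2ccccc2)c1OC | intermediate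
12 | 2‑{2‑(benzyloxy)‑5‑[(3R,4S)‑7‑(benzyloxy)‑3‑(3‑(benzyloxy)‑2,4‑dimethoxyphenyl)chroman‑4‑yl]‑4‑methoxyphenyl}acetaldehyde | COc1cc(OCc2ccccc2)c(CC=O)cc1[C@@H]1c2ccc(OCc3ccccc3)cc2OC[C@H]1c1ccc(OC)c(OCc2ccccc2)c1OC | intermediate
13 | 4‑(benzyloxy)‑2‑hydroxybenzaldehyde | O=Cc1ccc(OCc2ccccc2)cc1O | starting material
14 | 5‑(benzyloxy)‑2‑(hydroxymethyl)phenol | OCc1ccc(OCc2ccccc2)cc1O | intermediate
15 | 5‑(benzyloxy)‑2‑[(4‑methylbenzenesulfonyl)methyl]phenol | Cc1ccc(cc1)S(=O)(=O)Cc1ccc(OCc2ccccc2)cc1O | intermediate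
16 | 3‑(benzyloxy)‑6‑methylidenecyclohexa‑2,4‑dien‑1‑one (o‑quinone methide) | C=C1C=CC(OCc2ccccc2)=CC1=O | intermediate
17 | E‑enamine of 12 with (R)‑α,α‑diphenylprolinol trimethylsilyl ether | COc1cc(OCc2ccccc2)c(/C=C/N2CCC[C@@H]2C(O[Si](C)(C)C)(c2ccccc2)c2ccccc2)cc1[C@@H]1c2ccc(OCc3ccccc3)cc2OC[C@H]1c1ccc(OC)c(OCc2ccccc2)c1OC | intermediate
18 | (3R)‑7‑(benzyloxy)‑3‑{2‑(benzyloxy)‑5‑[(3R,4S)‑7‑(benzyloxy)‑3‑(3‑(benzyloxy)‑2,4‑dimethoxyphenyl)chroman‑4‑yl]‑4‑methoxyphenyl}chroman‑2‑ol (C2 anomers) | COc1cc(OCc2ccccc2)c([C@@H]2C(O)Oc3cc(OCc4ccccc4)ccc3C2)cc1[C@@H]1c2ccc(OCc3ccccc3)cc2OC[C@H]1c1ccc(OC)c(OCc2ccccc2)c1OC | intermediate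
19 | (3R)‑7‑(benzyloxy)‑3‑{2‑(benzyloxy)‑5‑[(3R,4S)‑7‑(benzyloxy)‑3‑(3‑(benzyloxy)‑2,4‑dimethoxyphenyl)chroman‑4‑yl]‑4‑methoxyphenyl}chroman | COc1cc(OCc2ccccc2)c([C@@H]2COc3cc(OCc4ccccc4)ccc3C2)cc1[C@@H]1c2ccc(OCc3ccccc3)cc2OC[C@H]1c1ccc(OC)c(OCc2ccccc2)c1OC | intermediate
20 | (3R)‑3‑{2‑hydroxy‑5‑[(3R,4S)‑7‑hydroxy‑3‑(3‑hydroxy‑2,4‑dimethoxyphenyl)chroman‑4‑yl]‑4‑methoxyphenyl}chroman‑7‑ol | COc1cc(O)c([C@@H]2COc3cc(O)ccc3C2)cc1[C@@H]1c2ccc(O)cc2OC[C@H]1c1ccc(OC)c(O)c1OC | target

**Total step count:** 14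
**Longest linear sequence:** 9 steps (1, 2, 4, 5, 8, 9, 12, 13, 14)

**Steps most likely to fail**

1. Step 12. The C3 configuration may erode if the product re‑enters the enamine/enol manifold, and the quinone methide may oligomerise or N‑alkylate the catalyst faster than it is intercepted. Fallback, from ester 11: LiOH in THF/H2O gives the carboxylic acid F1. F1 is activated in situ with pivaloyl chloride and iPr2NEt and combined with sulfone 15 under benzotetramisole catalysis, the catalyst enantiomer being chosen to give the 3R product. This ammonium‑enolate Michael addition/lactonisation onto quinone methide 16 again makes both ring bonds in one operation and should give the (3R)‑dihydrocoumarin F2. DIBAL‑H at −78 °C reduces F2 to lactol 18, where the route is rejoined.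

2. Step 8. The C4 cation may lose the C3 proton to an isoflav‑3‑ene, which scrambles C3 on reprotonation, and anti selectivity of the arene attack may be incomplete. Fallback, from 10 and 7: iodination of 10 (NIS, cat. TFA, MeCN) para to the benzyloxy group gives methyl 2‑[2‑(benzyloxy)‑5‑iodo‑4‑methoxyphenyl]acetate F3. Alcohol 7 is converted with SOCl2 and 2,6‑lutidine at −20 °C into the (3R)‑4‑chloroisoflavan F4, used crude as its C4 epimers. A nickel‑catalysed reductive cross‑electrophile coupling of F3 and F4 (NiBr2·diglyme, a bis(oxazoline) ligand matched to 4S, Mn, DMA) runs through the C4 radical without a free cation and should give ester 11 with the new aryl group anti to the C3 substituent.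

3. Step 13. The oxocarbenium ion may undergo β‑elimination to the 4H‑chromene enol ether, whose reprotonation and reduction would erode C3. Fallback, from lactol 18: phenyl chlorothionoformate, pyridine and DMAP give the anomeric O‑phenyl thionocarbonate F5. Bu3SnH and AIBN in toluene at 90 °C (Barton–McCombie deoxygenation) cleave the exocyclic C2–O bond homolytically, and the α‑oxy radical takes up hydrogen to give 19 without any cationic intermediate.

**Further compounds**
F1 | step 12 | 2‑{2‑(benzyloxy)‑5‑[(3R,4S)‑7‑(benzyloxy)‑3‑(3‑(benzyloxy)‑2,4‑dimethoxyphenyl)chroman‑4‑yl]‑4‑methoxyphenyl}acetic acid | COc1cc(OCc2ccccc2)c(CC(=O)O)cc1[C@@H]1c2ccc(OCc3ccccc3)cc2OC[C@H]1c1ccc(OC)c(OCc2ccccc2)c1OC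
F2 | step 12 | (3R)‑7‑(benzyloxy)‑3‑{2‑(benzyloxy)‑5‑[(3R,4S)‑7‑(benzyloxy)‑3‑(3‑(benzyloxy)‑2,4‑dimethoxyphenyl)chroman‑4‑yl]‑4‑methoxyphenyl}chroman‑2‑one | COc1cc(OCc2ccccc2)c([C@@H]2C(=O)Oc3cc(OCc4ccccc4)ccc3C2)cc1[C@@H]1c2ccc(OCc3ccccc3)cc2OC[C@H]1c1ccc(OC)c(OCc2ccccc2)c1OC
F3 | step 8 | methyl 2‑[2‑(benzyloxy)‑5‑iodo‑4‑methoxyphenyl]acetate | COC(=O)Cc1cc(I)c(OC)cc1OCc1ccccc1
F4 | step 8 | (3R)‑7‑(benzyloxy)‑3‑[3‑(benzyloxy)‑2,4‑dimethoxyphenyl]‑4‑chlorochroman (C4 epimers) | ClC1c2ccc(OCc3ccccc3)cc2OC[C@H]1c1ccc(OC)c(OCc2ccccc2)c1OC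
F5 | step 13 | O‑phenyl thionocarbonate of lactol 18 at C2 | COc1cc(OCc2ccccc2)c([C@@H]2C(OC(=S)Oc5ccccc5)Oc3cc(OCc4ccccc4)ccc3C2)cc1[C@@H]1c2ccc(OCc3ccccc3)cc2OC[C@H]1c1ccc(OC)c(OCc2ccccc2)c1OC
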